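**Retrosynthetic overview**
- The target is a linear tridepside: ring A (methyl 2-methoxy-6-methylbenzoate unit), ring B (2-methoxy-6-methylbenzoyl unit), ring C (orsellinoyl unit). No ring is built; all three benzene rings are bought intact.
- Both depside links are cut at the aryl C–O bond: an aryl boronate on ring A (or ring B) is joined to the carboxylic acid of ring B (or ring C).
- Each aryl boronate comes from the unfunctionalised arene by sterically controlled Ir C–H borylation, so rings A and B need no phenol protection.
- Ring C enters as 2,4-di-O-benzyl orsellinic acid, made from methyl orsellinate; the benzyl ethers are removed last by hydrogenolysis.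
- Order: ring A + ring B, then ring C, then debenzylation.

Assumption: the target has no stereocentre, so there is no configuration to set; methyl 2-methoxy-6-methylbenzoate, 2-methoxy-6-methylbenzoic acid and methyl orsellinate are taken as purchased.

**Step 1**
Reactants: 1 methyl 2-methoxy-6-methylbenzoate; 2 bis(pinacolato)diboron; 3 2-methoxy-6-methylbenzoic acid
Product: 5 methyl 2-methoxy-4-[(2-methoxy-6-methylbenzoyl)oxy]-6-methylbenzoate, via aryl pinacol boronate 4 (not isolated)
Conditions: 2 (1.0 equiv), [Ir(OMe)(cod)]2 (1.5 mol%), dtbpy (3 mol%), THF, 80 °C; evaporate (removes HBpin); then 3 (1.5 equiv), Cu(OTf)2 (1.0 equiv), pyridine (4 equiv), 4 Å molecular sieves, MeCN, dry air, 70 °C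
Reagents that add atoms: none
Why: Proposed new method: a one-pot meta-selective C–H acyloxylation in which Ir-catalysed C–H borylation places Bpin at C4 of 1 (the only C–H not next to a substituent) and the crude boronate 4 is coupled with the carboxylate of 3 at divalent copper (boron-to-copper transmetalation, oxidation to an aryl trivalent copper carboxylate, C–O reductive elimination, air returning monovalent copper to the divalent state); the closest known reactions are the Cu(OTf)2-mediated Chan–Lam esterification of arylboronic acids with carboxylic acids and the Cu(OTf)2/pyridine-mediated coupling of aryl pinacol boronates with weak anionic nucleophiles, and what is new is the pinacol boronate partner, the di-ortho-substituted benzoic acid and the telescoping with the borylation.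

**Step 2**
Reactants: 6 methyl orsellinate (methyl 2,4-dihydroxy-6-methylbenzoate)
Product: 8 di-O-benzylorsellinic acid (2,4-bis(benzyloxy)-6-methylbenzoic acid), via methyl di-O-benzylorsellinate 7 (not isolated)
Conditions: BnBr (2.4 equiv), K2CO3 (3 equiv), DMSO, 60 °C; then KOH (6 equiv), H2O, 100 °C; then aq. HCl, 0 °C
Reagents that add atoms: benzyl bromide, BrCc1ccccc1; potassium hydroxide, [K+].[OH-]
Why: Williamson O-benzylation of both phenols (the chelated 2-OH needs the warm carbonate/DMSO medium) followed by saponification of the hindered methyl ester with poorly solvated hydroxide in wet DMSO.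

**Step 3**
Reactants: 5 methyl 2-methoxy-4-[(2-methoxy-6-methylbenzoyl)oxy]-6-methylbenzoate; 2 bis(pinacolato)diboron; 8 2,4-bis(benzyloxy)-6-methylbenzoic acid
Product: 10 methyl 4-[(4-{[2,4-bis(benzyloxy)-6-methylbenzoyl]oxy}-2-methoxy-6-methylbenzoyl)oxy]-2-methoxy-6-methylbenzoate, via didepside pinacol boronate 9 (not isolated)
Conditions: 2 (1.0 equiv), [Ir(OMe)(cod)]2 (2 mol%), dtbpy (4 mol%), THF, 80 °C; evaporate; then 8 (1.5 equiv), Cu(OTf)2 (1.0 equiv), pyridine (4 equiv), 4 Å molecular sieves, MeCN, dry air, 70 °C
Reagents that add atoms: none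
Why: Proposed new method: the same one-pot C–H borylation/copper-mediated acyloxylation as in step 1, where borylation goes only to C4 of ring B because both C–H bonds of ring A sit between two substituents, and the boronate 9 then transfers its aryl group to divalent copper carrying the carboxylate of 8 for C–O reductive elimination from trivalent copper; the closest known reaction is again the Cu(OTf)2-mediated Chan–Lam esterification of arylboronic acids, here extended to a pinacol boronate that already carries a depside ester.

**Step 4**
Reactants: 10 methyl 4-[(4-{[2,4-bis(benzyloxy)-6-methylbenzoyl]oxy}-2-methoxy-6-methylbenzoyl)oxy]-2-methoxy-6-methylbenzoate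
Product: 11 methyl 4-({4-[(2,4-dihydroxy-6-methylbenzoyl)oxy]-2-methoxy-6-methylbenzoyl}oxy)-2-methoxy-6-methylbenzoate (target)
Conditions: H2 (1 atm), Pd/C (10 wt%), EtOAc/THF, rt
Reagents that add atoms: none
Why: Hydrogenolysis of the two aryl benzyl ethers over zerovalent palladium on carbon leaves the hindered aryl esters, the methyl ester and the methyl ethers untouched, as in classical depside syntheses.

**Compound list**
1 | methyl 2-methoxy-6-methylbenzoate | COC(=O)c1c(C)cccc1OC | starting material
2 | bis(pinacolato)diboron | CC1(C)OB(OC1(C)C)B1OC(C)(C)C(C)(C)O1 | starting material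
3 | 2-methoxy-6-methylbenzoic acid | COc1cccc(C)c1C(=O)O | starting material
4 | methyl 2-methoxy-6-methyl-4-(4,4,5,5-tetramethyl-1,3,2-dioxaborolan-2-yl)benzoate | COC(=O)c1c(C)cc(B2OC(C)(C)C(C)(C)O2)cc1OC | intermediate
5 | methyl 2-methoxy-4-[(2-methoxy-6-methylbenzoyl)oxy]-6-methylbenzoate | COC(=O)c1c(C)cc(OC(=O)c2c(C)cccc2OC)cc1OC | intermediate
6 | methyl orsellinate (methyl 2,4-dihydroxy-6-methylbenzoate) | COC(=O)c1c(C)cc(O)cc1O | starting material
7 | methyl 2,4-bis(benzyloxy)-6-methylbenzoate | COC(=O)c1c(C)cc(OCc2ccccc2)cc1OCc1ccccc1 | intermediate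
8 | 2,4-bis(benzyloxy)-6-methylbenzoic acid | OC(=O)c1c(C)cc(OCc2ccccc2)cc1OCc1ccccc1 | intermediate
9 | methyl 2-methoxy-4-{[2-methoxy-6-methyl-4-(4,4,5,5-tetramethyl-1,3,2-dioxaborolan-2-yl)benzoyl]oxy}-6-methylbenzoate | COC(=O)c1c(C)cc(OC(=O)c2c(C)cc(B3OC(C)(C)C(C)(C)O3)cc2OC)cc1OC | intermediate
10 | methyl 4-[(4-{[2,4-bis(benzyloxy)-6-methylbenzoyl]oxy}-2-methoxy-6-methylbenzoyl)oxy]-2-methoxy-6-methylbenzoate | COC(=O)c1c(C)cc(OC(=O)c2c(C)cc(OC(=O)c3c(C)cc(OCc4ccccc4)cc3OCc5ccccc5)cc2OC)cc1OC | intermediate
11 | methyl 4-({4-[(2,4-dihydroxy-6-methylbenzoyl)oxy]-2-methoxy-6-methylbenzoyl}oxy)-2-methoxy-6-methylbenzoate (achiral) | COC(=O)c1c(C)cc(OC(=O)c2c(C)cc(OC(=O)c3c(C)cc(O)cc3O)cc2OC)cc1OC | target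

**Totals**
Total step count: 4. Longest linear sequence: 3 steps (1 → 5 → 10 → 11); the ring C acid 8 is made in one side step.

**Three steps most likely to fail**

Step 1 (proposed new method). The copper stage may give protodeboronation or phenol instead of the aryl ester, because the pinacol boronate transmetalates slowly and the carboxylate is a weak coupling partner. The fallback uses known chemistry and makes the depside bond at the acyl carbon. It sets out from 1: the same Ir borylation gives 4, which is oxidised in the same flask with 2KHSO5·KHSO4·K2SO4 in aqueous acetone to methyl 4-hydroxy-2-methoxy-6-methylbenzoate F1. Acid 3 is activated with TFAA in toluene as 2-methoxy-6-methylbenzoic trifluoroacetic anhydride F2, which acylates F1 at rt (the classical depside esterification of hindered acids). This comes back to the route at 5. Any F1 formed as a by-product of the new step can be converted the same way.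

Step 2. Hydrolysis of the di-ortho-substituted ester 7 may stall, or the forcing base may degrade the material. The fallback replaces hydrolysis by a redox detour and sets out from 7, isolated after the benzylation stage. LiAlH4 in THF reduces it to [2,4-bis(benzyloxy)-6-methylphenyl]methanol F3. MnO2 in CH2Cl2 gives 2,4-bis(benzyloxy)-6-methylbenzaldehyde F4. Pinnick oxidation (NaClO2, NaH2PO4, 2-methyl-2-butene, tBuOH/H2O) gives the acid, coming back to the route at 8.

Step 3 (proposed new method on the larger substrate). Besides the risks of step 1, the borylation must distinguish two rings and the boronate already carries an aryl ester. The fallback uses known chemistry and sets out from 5: Ir borylation to 9, then oxidation in the same flask with 2KHSO5·KHSO4·K2SO4 in aqueous acetone, gives methyl 4-[(4-hydroxy-2-methoxy-6-methylbenzoyl)oxy]-2-methoxy-6-methylbenzoate F5. Acid 8 is activated with TFAA in toluene as 2,4-bis(benzyloxy)-6-methylbenzoic trifluoroacetic anhydride F6, which acylates F5 at rt. This comes back to the route at 10.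

**Further compounds**
F1 | step 1 | methyl 4-hydroxy-2-methoxy-6-methylbenzoate | COC(=O)c1c(C)cc(O)cc1OC
F2 | step 1 | 2-methoxy-6-methylbenzoic trifluoroacetic anhydride | COc1cccc(C)c1C(=O)OC(=O)C(F)(F)F
F3 | step 2 | [2,4-bis(benzyloxy)-6-methylphenyl]methanol | OCc1c(C)cc(OCc2ccccc2)cc1OCc1ccccc1
F4 | step 2 | 2,4-bis(benzyloxy)-6-methylbenzaldehyde | O=Cc1c(C)cc(OCc2ccccc2)cc1OCc1ccccc1
F5 | step 3 | methyl 4-[(4-hydroxy-2-methoxy-6-methylbenzoyl)oxy]-2-methoxy-6-methylbenzoate | COC(=O)c1c(C)cc(OC(=O)c2c(C)cc(O)cc2OC)cc1OC
F6 | step 3 | 2,4-bis(benzyloxy)-6-methylbenzoic trifluoroacetic anhydride | Cc1cc(OCc2ccccc2)cc(OCc2ccccc2)c1C(=O)OC(=O)C(F)(F)F
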